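**Plan**

- Atom labels are the positions of the non-hydrogen atoms in the target SMILES. Retrosynthesis: both epoxyquinol rings go back to p-dimethoxyarenes; the methyl bonds C2–C1 and C27–C28 and the ring-ether bonds C2–O3 and C27–O26 go back to two ester/carbinol pairs; C4–C5, C6–C14, C25–C17 and C16–C15 are cut together to two arynes and a four-membered ring.
- Enabling feature: C14, C4, C25 and C15 are the four sp3 carbons of the eight-membered carbocycle. Closing C4 to C14 and C25 to C15 in thought leaves a cyclobutane; the real carbocycle is that ring with the alkene pairs C5=C6 and C17=C16 set into those two bonds.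
- Forward order of rings: cyclobutane by [2+2] photocycloaddition; carbocycle by double aryne insertion (four to six to eight); two bridging lactones, later the pyrans; last the two epoxides on the dearomatised rings.
- During the insertions one of C4/C25 is kept as an acetoxy carbinol, because a free 1,2-dione would tautomerise to a naphthalenediol after the first insertion.
- Stereochemistry: C4/C25 by catalyst-controlled transfer hydrogenation of the dione; C14/C15 by equilibration into the only doubly lactonisable arrangement; C2/C27, the epoxides and C12/C18 by reagent approach to the outer face of the rigid cage.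

Key step: step 8

Remark: every cyclobutane and carbocycle intermediate before the asymmetric reduction is carried as a racemate or diastereomer mixture, because each of its stereocentres is later erased or equilibrated; the SMILES then show one representative isomer or leave labile centres open.

**Route**

Step 1
Reactants: 1 2,5-dimethoxyphenol
Product: 2 2,5-dimethoxyphenyl N-isopropylcarbamate
Conditions: i-PrNCO, Et3N (cat.), CH2Cl2, 23 °C
Reagents that add atoms: isopropyl isocyanate, CC(C)N=C=O
Why: Base-catalysed addition of the phenol to the isocyanate (carbamoylation) installs the group that will direct ortho-metalation.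

Step 2
Reactants: 2 2,5-dimethoxyphenyl N-isopropylcarbamate
Product: 6 3,6-dimethoxy-2-(trimethylsilyl)phenyl N-isopropylcarbamate, via N-silylcarbamate 3 (not isolated), via aryllithium 4 (not isolated), via disilyl carbamate 5 (not isolated)
Conditions: TBSOTf, TMEDA, Et2O, 0 → 23 °C; n-BuLi, TMEDA, −78 °C; TMSCl, −78 → 23 °C; aq. NaHSO4
Reagents that add atoms: chlorotrimethylsilane, C[Si](C)(C)Cl
Why: Directed ortho-metalation: after N-silylation in the flask, the carbamate and the neighbouring methoxy group both direct lithiation to the single position between them, and the aryllithium is silylated.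

Step 3
Reactants: 6 3,6-dimethoxy-2-(trimethylsilyl)phenyl N-isopropylcarbamate
Product: 8 3,6-dimethoxy-2-(trimethylsilyl)phenyl trifluoromethanesulfonate, via silylphenol 7 (not isolated)
Conditions: Et2NH, DBU, MeCN, 40 °C; then PhNTf2, 23 °C
Reagents that add atoms: N-phenylbis(trifluoromethanesulfonimide), O=S(=O)(N(c1ccccc1)S(=O)(=O)C(F)(F)F)C(F)(F)F
Why: E1cB cleavage of the N–H carbamate (isocyanate scavenged by diethylamine) frees the hindered phenoxide, which is triflated to the o-silylaryl triflate aryne precursor.

Step 4
Reactants: 9 diethyl fumarate; 10 vinylene carbonate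
Product: 11 diethyl 3-oxo-2,4-dioxabicyclo[3.2.0]heptane-6,7-dicarboxylate (carbonate cis-fused, esters trans, racemic)
Conditions: hν (300 nm), acetone (sensitiser and solvent), 10 °C
Reagents that add atoms: none
Why: Triplet-sensitised [2+2] photocycloaddition of vinylene carbonate to an alkene; the carbonate ring enforces the cis fusion and stepwise biradical closure leaves the esters trans, neither relationship being needed later.

Step 5
Reactants: 11 the cyclobutane carbonate
Product: 12 diethyl 3,4-dihydroxycyclobutane-1,2-dicarboxylate (hydroxyls cis, esters trans, racemic)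
Conditions: K2CO3 (cat.), EtOH, 0 °C
Reagents that add atoms: none
Why: Transesterification of the strained cyclic carbonate with ethanol releases the cis-diol under conditions mild enough to spare the β-hydroxy esters from retro-aldol ring opening.

Step 6
Reactants: 12 the cis-diol
Product: 14 diethyl 3-acetoxy-4-hydroxycyclobutane-1,2-dicarboxylate (both mono-acetates carried), via cyclic orthoacetate 13 (not isolated)
Conditions: MeC(OMe)3, PPTS (cat.), CH2Cl2, 23 °C; then AcOH/H2O (4:1), 23 °C
Reagents that add atoms: trimethyl orthoacetate, CC(OC)(OC)OC; water, O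
Why: Mono-acylation of a cis-1,2-diol through its cyclic orthoester, whose acid hydrolysis can deliver only one acetate per diol.

Step 7
Reactants: 14 the hydroxy acetate
Product: 15 diethyl 3-acetoxy-4-oxocyclobutane-1,2-dicarboxylate (diastereomer mixture, partly enolised)
Conditions: Dess–Martin periodinane, NaHCO3, CH2Cl2, 0 → 23 °C
Reagents that add atoms: none
Why: Dess–Martin oxidation of the remaining secondary alcohol under buffered, non-basic conditions gives the cyclobutanone β-ketoester without touching its labile α-centre deliberately.

Step 8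
Reactants: 15 diethyl 3-acetoxy-4-oxocyclobutane-1,2-dicarboxylate; 8 3,6-dimethoxy-2-(trimethylsilyl)phenyl trifluoromethanesulfonate (two equivalents)
Product: 19 diethyl 6-acetoxy-1,4,7,10-tetramethoxy-5-oxo-5,6,11,12-tetrahydrodibenzo[a,e][8]annulene-11,12-dicarboxylate (diastereomer mixture), via 3,6-dimethoxybenzyne 16 (not isolated), via acetoxytetralone 17 (not isolated), via oxotetralin ketoester 18 (not isolated)
Conditions: CsF, n-Bu4NOAc (cat.), MeCN, 23 → 60 °C
Reagents that add atoms: none
Why: Proposed new method: fluoride converts 8 into aryne 16, the β-ketoester enolate of 15 attacks it through C14, the resulting aryl anion adds to the adjacent cyclobutanone carbonyl C4 (4-exo), and the strained benzocyclobutenoxide fragments by retro-aldol cleavage of C4–C14 to give tetralone 17 (bonds C6–C14 and C4–C5 made, four-membered ring expanded to six). Acetate or fluoride then enolises the α-acetoxy ketone and the acetyl group shifts from O25 to O4 across the enediol, which moves the carbonyl to C25 and makes C15 a β-ketoester carbon (18), so that a second aryne is inserted into C25–C15 in the same way (bonds C16–C15 and C25–C17 made, six-membered ring expanded to the eight-membered carbocycle). The closest known reactions are the aryne acyl-alkylation of cyclic β-ketoesters with two-carbon ring expansion and the base-induced transposition of ketol acetates; a cyclobutanone substrate and the three events in one flask are without precedent. The carbocycle is therefore closed by two successive ring expansions and not by an end-to-end cyclisation, and none of the three stereocentres of 19 (C4, C14, C15) is controlled, because C4 is oxidised in step 10 and C14/C15 are equilibrated in steps 9 and 13. Needed are attack of each aryl anion on the neighbouring ketone (the nearest and most electrophilic carbonyl, favoured over ester and acetate carbonyls) and survival of the six-membered intermediates: with C25 or C4 held as an acetoxy carbinol no tautomer of 17 or 18 is a naphthalenediol, the trap that a free cyclobutane-1,2-dione would meet after the first insertion. The symmetrical aryne removes any question of regiochemistry.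

Step 9
Reactants: 19 the acetoxy ketone
Product: 20 diethyl 6-hydroxy-1,4,7,10-tetramethoxy-5-oxo-5,6,11,12-tetrahydrodibenzo[a,e][8]annulene-11,12-dicarboxylate (diastereomer mixture)
Conditions: K2CO3, EtOH, 0 °C, argon
Reagents that add atoms: none
Why: Carbonate-mediated transesterification removes the acetate, and the same base should equilibrate the two benzylic ester centres towards the trans arrangement.

Step 10
Reactants: 20 the hydroxy ketone
Product: 21 diethyl 1,4,7,10-tetramethoxy-5,6-dioxo-5,6,11,12-tetrahydrodibenzo[a,e][8]annulene-11,12-dicarboxylate (trans-diester, racemic)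
Conditions: Dess–Martin periodinane, CH2Cl2, 23 °C
Reagents that add atoms: none
Why: Dess–Martin oxidation of a benzoin-type ketol to the benzil-type 1,2-diketone; no stereocentre is formed and the carbinol centre of 20 disappears.

Step 11
Reactants: 21 the tetramethoxy dione
Product: 22 diethyl 4,7-dihydroxy-1,10-dimethoxy-5,6-dioxo-5,6,11,12-tetrahydrodibenzo[a,e][8]annulene-11,12-dicarboxylate (phenols at C12 and C18; racemic)
Conditions: BCl3, CH2Cl2, −78 → 0 °C
Reagents that add atoms: none
Why: Chelation-controlled ether cleavage: BCl3 bound to each aryl ketone removes only the methyl ether ortho to it, which differentiates the two oxygens of each ring for the later regioselective monoketal formation.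

Step 12
Reactants: 22 the bis-phenol dione
Product: 23 diethyl (5S,6S)-4,5,6,7-tetrahydroxy-1,10-dimethoxy-5,6,11,12-tetrahydrodibenzo[a,e][8]annulene-11,12-dicarboxylate (C4 and C25 both S; both trans-diester series at C14/C15)
Conditions: RuCl(p-cymene)[(R,R)-TsDPEN] (cat.), HCO2H/Et3N (5:2), DMF, 40 °C
Reagents that add atoms: none
Why: Noyori asymmetric transfer hydrogenation of a benzil-type diketone: the ruthenium hydride should reduce the first carbonyl under catalyst control and the second through the hydroxy ketone to the anti diol, the ligand antipode being chosen by analogy with benzil (where the (S,S)-ligand gives the (R,R)-diol) so that C4 and C25 both become S.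

Step 13
Reactants: 23 the diol diester
Product: 24 bis-lactone (carbocycle bridged by C14–C2(=O)–O3–C4 and C15–C27(=O)–O26–C25; OH at C12 and C18, OMe at C7 and C23)
Conditions: DBU, toluene, 90 °C
Reagents that add atoms: none
Why: Base-mediated lactonisation (transesterification) under thermodynamic control: DBU epimerises the benzylic ester centres until each ester is cis to the hydroxyl across its arene, the only arrangement that can close both six-membered lactones, so the S,S-diol fixes C14 and C15 as S,S.

Step 14
Reactants: 24 the bis-lactone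
Product: 25 bis-lactol (C2 and C27 as CH–OH, anomer mixture)
Conditions: i-Bu2AlH, CH2Cl2, −78 °C
Reagents that add atoms: none
Why: Half-reduction of lactones to lactols with i-Bu2AlH at low temperature; the anomeric configuration is irrelevant because it is ionised in step 16.

Step 15
Reactants: 25 the bis-lactol
Product: 26 tetraacetate (anomeric acetates at C2 and C27, aryl acetates at C12 and C18)
Conditions: Ac2O, pyridine, DMAP (cat.), CH2Cl2, 0 → 23 °C
Reagents that add atoms: acetic anhydride, CC(=O)OC(C)=O
Why: DMAP-catalysed acetylation installs the anomeric leaving groups and masks the phenols in one operation.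

Step 16
Reactants: 26 the tetraacetate
Product: 27 bis-C-methyl pyran bis(aryl acetate) (C2 and C27 both R)
Conditions: AlMe3, TMSOTf (cat.), CH2Cl2, −78 → −20 °C
Reagents that add atoms: trimethylaluminium, C[Al](C)C
Why: Lewis-acid substitution of anomeric acetates through bridged oxocarbenium ions with AlMe3 as methyl donor: methyl should enter each cation from the open face, the other being covered by the arene edge of the opposite half, which gives R at C2 and C27.

Step 17
Reactants: 27 the bis(aryl acetate)
Product: 28 bis-phenol (OH at C12 and C18, OMe at C7 and C23, pyran rings complete)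
Conditions: K2CO3, MeOH, 0 → 23 °C
Reagents that add atoms: none
Why: Methanolysis of the aryl acetates liberates the two p-methoxyphenols.

Step 18
Reactants: 28 the bis-phenol
Product: 29 bis(quinone monoketal) (C12 and C18 ketones, C7 and C23 dimethyl ketals)
Conditions: PhI(OAc)2, MeOH, 0 °C
Reagents that add atoms: methanol, CO
Why: Hypervalent-iodine oxidative dearomatisation of p-methoxyphenols in methanol gives quinone monoketals whose carbonyl sits at the former phenol carbon, as the regiochemistry of the epoxyquinols requires.

Step 19
Reactants: 29 the bis(quinone monoketal)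
Product: 30 bis(epoxy ketone) (epoxides C9–C11 and C20–C22, configured as in the target)
Conditions: t-BuOOH, DBU, CH2Cl2, 0 → 23 °C
Reagents that add atoms: tert-butyl hydroperoxide, CC(C)(C)OO
Why: Weitz–Scheffer nucleophilic epoxidation of the disubstituted enone bond of each monoketal; the peroxide should add to the outer face of each ring, the inner face being covered by the O–CH(Me) bridge of the other half, which sets C9, C11, C20 and C22.

Step 20
Reactants: 30 the bis(epoxy ketone)
Product: 31 bis(epoxy alcohol) bis(dimethyl ketal) (each hydroxyl trans to its epoxide)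
Conditions: NaBH4, CeCl3·7H2O, MeOH, −78 °C
Reagents that add atoms: none
Why: Luche 1,2-reduction of the epoxy enones: hydride should reach C12 and C18 from the same outer face, the inner face being blocked by O26/O3 and the bridge C–H of the partner half, which places each hydroxyl trans to its epoxide.

Step 21
Reactants: 31 the bis(dimethyl ketal)
Product: 32 epoxytwinol A
Conditions: TsOH·H2O (cat.), acetone/H2O, 0 → 23 °C
Reagents that add atoms: water, O
Why: Acid-catalysed hydrolysis (transketalisation to acetone) of the allylic dimethyl ketals unveils the two enones under conditions that leave the epoxides and the bridging ethers intact.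

**Compound list**

1 | 2,5-dimethoxyphenol | COc1ccc(OC)c(O)c1 | starting material
2 | 2,5-dimethoxyphenyl N-isopropylcarbamate | COc1ccc(OC)c(OC(=O)NC(C)C)c1 | intermediate
3 | N-(tert-butyldimethylsilyl) derivative of 2 | COc1ccc(OC)c(OC(=O)N(C(C)C)[Si](C)(C)C(C)(C)C)c1 | intermediate (not isolated)
4 | 6-lithio derivative of 3 (lithium between carbamate oxygen and 5-methoxy) | COc1ccc(OC)c(OC(=O)N(C(C)C)[Si](C)(C)C(C)(C)C)c1[Li] | intermediate (not isolated)
5 | 3,6-dimethoxy-2-(trimethylsilyl)phenyl N-isopropyl-N-(tert-butyldimethylsilyl)carbamate | COc1ccc(OC)c(OC(=O)N(C(C)C)[Si](C)(C)C(C)(C)C)c1[Si](C)(C)C | intermediate (not isolated)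
6 | 3,6-dimethoxy-2-(trimethylsilyl)phenyl N-isopropylcarbamate | COc1ccc(OC)c(OC(=O)NC(C)C)c1[Si](C)(C)C | intermediate
7 | 3,6-dimethoxy-2-(trimethylsilyl)phenol | COc1ccc(OC)c(O)c1[Si](C)(C)C | intermediate (not isolated)
8 | 3,6-dimethoxy-2-(trimethylsilyl)phenyl trifluoromethanesulfonate | COc1ccc(OC)c(OS(=O)(=O)C(F)(F)F)c1[Si](C)(C)C | intermediate
9 | diethyl fumarate | CCOC(=O)/C=C/C(=O)OCC | starting material
10 | vinylene carbonate | O=C1OC=CO1 | starting material
11 | diethyl 3-oxo-2,4-dioxabicyclo[3.2.0]heptane-6,7-dicarboxylate (cis-fused, esters trans, racemic) | CCOC(=O)[C@@H]1[C@@H](C(=O)OCC)[C@@H]2OC(=O)O[C@H]12 | intermediate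
12 | diethyl 3,4-dihydroxycyclobutane-1,2-dicarboxylate (hydroxyls cis, esters trans, racemic) | CCOC(=O)[C@@H]1[C@@H](C(=O)OCC)[C@H](O)[C@@H]1O | intermediate
13 | cyclic methyl orthoacetate of 12 | CCOC(=O)[C@@H]1[C@@H](C(=O)OCC)[C@@H]2OC(C)(OC)O[C@H]12 | intermediate (not isolated)
14 | diethyl 3-acetoxy-4-hydroxycyclobutane-1,2-dicarboxylate (one of the two mono-acetates shown, racemic) | CCOC(=O)[C@@H]1[C@@H](C(=O)OCC)[C@H](OC(C)=O)[C@@H]1O | intermediate
15 | diethyl 3-acetoxy-4-oxocyclobutane-1,2-dicarboxylate (representative diastereomer, racemic) | CCOC(=O)[C@@H]1[C@@H](C(=O)OCC)[C@H](OC(C)=O)C1=O | intermediate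
16 | 3,6-dimethoxybenzyne | COC1=CC=C(OC)C#C1 | intermediate (not isolated)
17 | diethyl 3-acetoxy-5,8-dimethoxy-4-oxo-1,2,3,4-tetrahydronaphthalene-1,2-dicarboxylate (diastereomer mixture, centres open) | CCOC(=O)C1C(C(=O)OCC)C(OC(C)=O)C(=O)c2c(OC)ccc(OC)c21 | intermediate (not isolated)
18 | diethyl 4-acetoxy-5,8-dimethoxy-3-oxo-1,2,3,4-tetrahydronaphthalene-1,2-dicarboxylate (diastereomer mixture, centres open) | CCOC(=O)C1C(C(=O)OCC)C(=O)C(OC(C)=O)c2c(OC)ccc(OC)c21 | intermediate (not isolated)
19 | diethyl 6-acetoxy-1,4,7,10-tetramethoxy-5-oxo-5,6,11,12-tetrahydrodibenzo[a,e][8]annulene-11,12-dicarboxylate (diastereomer mixture, centres open) | CCOC(=O)C1C(C(=O)OCC)c2c(OC)ccc(OC)c2C(=O)C(OC(C)=O)c2c(OC)ccc(OC)c21 | intermediate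
20 | diethyl 6-hydroxy-1,4,7,10-tetramethoxy-5-oxo-5,6,11,12-tetrahydrodibenzo[a,e][8]annulene-11,12-dicarboxylate (diastereomer mixture, centres open) | CCOC(=O)C1C(C(=O)OCC)c2c(OC)ccc(OC)c2C(=O)C(O)c2c(OC)ccc(OC)c21 | intermediate
21 | diethyl 1,4,7,10-tetramethoxy-5,6-dioxo-5,6,11,12-tetrahydrodibenzo[a,e][8]annulene-11,12-dicarboxylate (trans, racemic; one antipode drawn) | CCOC(=O)[C@@H]1c2c(OC)ccc(OC)c2C(=O)C(=O)c2c(OC)ccc(OC)c2[C@H]1C(=O)OCC | intermediate
22 | diethyl 4,7-dihydroxy-1,10-dimethoxy-5,6-dioxo-5,6,11,12-tetrahydrodibenzo[a,e][8]annulene-11,12-dicarboxylate (trans, racemic; one antipode drawn) | CCOC(=O)[C@@H]1c2c(OC)ccc(O)c2C(=O)C(=O)c2c(O)ccc(OC)c2[C@H]1C(=O)OCC | intermediate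
23 | diethyl (5S,6S)-4,5,6,7-tetrahydroxy-1,10-dimethoxy-5,6,11,12-tetrahydrodibenzo[a,e][8]annulene-11,12-dicarboxylate (ester centres open: both trans series) | O[C@H]1c2c(c(OC)ccc2O)C(C(=O)OCC)C(C(=O)OCC)c2c(c(O)ccc2OC)[C@@H]1O | intermediate
24 | bis-lactone (4S,14S,15S,25S; lactone bridges C14–C2(=O)–O3–C4 and C15–C27(=O)–O26–C25; OH at C12/C18, OMe at C7/C23) | O=C1O[C@H]2c3c(c(OC)ccc3O)[C@@H]1[C@H]1c3c(c(O)ccc3OC)[C@@H]2OC1=O | intermediate
25 | bis-lactol of 24 (C2 and C27 CH–OH, anomers open) | OC1O[C@H]2c3c(c(OC)ccc3O)[C@@H]1[C@H]1c3c(c(O)ccc3OC)[C@@H]2OC1O | intermediate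
26 | tetraacetate of 25 (anomeric and aryl acetates; anomers open) | CC(=O)OC1O[C@H]2c3c(c(OC)ccc3OC(C)=O)[C@@H]1[C@H]1c3c(c(OC(C)=O)ccc3OC)[C@@H]2OC1OC(C)=O | intermediate
27 | bis-C-methyl pyran bis(aryl acetate) (2R,4S,14S,15S,25S,27R) | C[C@H]1O[C@H]2c3c(c(OC)ccc3OC(C)=O)[C@@H]1[C@H]1c3c(c(OC(C)=O)ccc3OC)[C@@H]2O[C@@H]1C | intermediate
28 | bis-phenol (OH at C12/C18, OMe at C7/C23) | C[C@H]1O[C@H]2c3c(c(OC)ccc3O)[C@@H]1[C@H]1c3c(c(O)ccc3OC)[C@@H]2O[C@@H]1C | intermediate
29 | bis(quinone monoketal) (C12/C18 ketones, C7/C23 dimethyl ketals) | C[C@H]1O[C@H]2C3=C(C(OC)(OC)C=CC3=O)[C@@H]1[C@H]1C3=C(C(=O)C=CC3(OC)OC)[C@@H]2O[C@@H]1C | intermediate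
30 | bis(epoxy ketone) (epoxides C9–C11 and C20–C22 on the outer faces) | C[C@H]1O[C@H]2C3=C(C(OC)(OC)[C@@H]4O[C@@H]4C3=O)[C@@H]1[C@H]1C3=C(C(=O)[C@H]4O[C@H]4C3(OC)OC)[C@@H]2O[C@@H]1C | intermediate
31 | bis(epoxy alcohol) bis(dimethyl ketal) (hydroxyls trans to the epoxides) | C[C@H]1O[C@H]2C3=C(C(OC)(OC)[C@@H]4O[C@@H]4[C@H]3O)[C@@H]1[C@H]1C3=C([C@H](O)[C@H]4O[C@H]4C3(OC)OC)[C@@H]2O[C@@H]1C | intermediate
32 | epoxytwinol A | C[C@H]1O[C@H]2C3=C(C(=O)[C@@H]4O[C@@H]4[C@H]3O)[C@@H]1[C@H]1C3=C([C@H](O)[C@H]4O[C@H]4C3=O)[C@@H]2O[C@@H]1C | target

**Step count and risks**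

Total: 21 steps. Longest linear sequence: 18 steps (steps 4–21, from diethyl fumarate and vinylene carbonate); the aryne precursor is a three-step branch (steps 1–3) that joins at step 8.

Steps most likely to fail:

1. Step 8. After the first insertion the tetralone may lose acetic acid by E1cB elimination through its ester enolate and aromatise, the acetyl transposition may lag behind aryne generation so that the second aryne is wasted, or fluoride may open the cyclobutanone by retro-Claisen cleavage before arylation. Fallback, setting out from 15 and 8 and returning at 19: the one-flask cascade is given up and the three events are run as separate operations, each a reaction type with direct precedent. Compound 15 is treated with one equivalent of 8 (KF, 18-crown-6, THF, 0 °C), which is the acyl-alkylation of a cyclic β-ketoester, and 17 is isolated. The acetate-catalysed ketol-acetate transposition (n-Bu4NOAc, MeCN, 50 °C) then gives isolated 18. Finally the established two-carbon ring expansion of a six-membered cyclic β-ketoester with the second equivalent of 8 (CsF, MeCN, 80 °C) gives 19. No compound outside the list is made.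

2. Step 12. The conformational bias of the trans-diester ring may oppose the catalyst for one antipode of racemic 22, so that reduction stops at the hydroxy ketone or gives the mirror-image carbinol pair and enantiomeric purity is eroded; the chelated o-hydroxyaryl ketones may also turn over slowly. Fallback, setting out from 22 and returning at 24: the dione is reduced without absolute control (NaBH4, CeCl3·7H2O, MeOH/THF, −40 °C) to the racemic trans-diol, that is 23 together with the enantiomeric diol F1. The mixture is lactonised as in step 13 to the racemic bis-lactone, 24 together with the enantiomeric bis-lactone F2. The antipodes are separated by preparative chromatography on a chiral stationary phase, and 24 goes on to step 14.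

3. Step 20. Hydride delivery anti to the new epoxide, the usual course for α,β-epoxy ketones, may override the shielding by the cage and give the cis-epoxy alcohols. Fallback, setting out from 30 and returning at 31: the cis isomer is made on purpose with a bulky hydride (LiBH(s-Bu)3, THF, −78 °C) to give the bis(cis-epoxy alcohol) F3. Both carbinol centres are inverted by Mitsunobu reaction (4-nitrobenzoic acid, PPh3, DIAD, toluene, 0 °C) to the bis(4-nitrobenzoate) F4, and the esters are cleaved (K2CO3, MeOH, 0 °C) to give 31.

Further compounds
F0 | step 8 | none | none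
F1 | step 12 | enantiomer of diol 23 (carbinol centres R,R) | O[C@@H]1c2c(c(OC)ccc2O)C(C(=O)OCC)C(C(=O)OCC)c2c(c(O)ccc2OC)[C@H]1O
F2 | step 12 | enantiomer of bis-lactone 24 | O=C1O[C@@H]2c3c(c(OC)ccc3O)[C@H]1[C@@H]1c3c(c(O)ccc3OC)[C@H]2OC1=O
F3 | step 20 | bis(cis-epoxy alcohol), C12/C18 epimer of 31 | C[C@H]1O[C@H]2C3=C(C(OC)(OC)[C@@H]4O[C@@H]4[C@@H]3O)[C@@H]1[C@H]1C3=C([C@@H](O)[C@H]4O[C@H]4C3(OC)OC)[C@@H]2O[C@@H]1C
F4 | step 20 | bis(4-nitrobenzoate) of 31 | C[C@H]1O[C@H]2C3=C(C(OC)(OC)[C@@H]4O[C@@H]4[C@H]3OC(=O)c5ccc(cc5)[N+](=O)[O-])[C@@H]1[C@H]1C3=C([C@H](OC(=O)c5ccc(cc5)[N+](=O)[O-])[C@H]4O[C@H]4C3(OC)OC)[C@@H]2O[C@@H]1C
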